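**Retrosynthetic overview**

1. Target 42 ⇐ tris-silyl ether 41 ⇐ iodide 34 + α-phenylthio lactone 37 (butenolide made last by enolate alkylation and sulfoxide elimination); the three CH2OH groups ⇐ one LiAlH4 reduction of triester 30.
2. 30 ⇐ decalone 27 (C1 ketone removed via its enol triflate) ⇐ acyclic vinyl ketone–alkylidene malonate 24: rings B and A close in one operation by an intramolecular double Michael addition (formal [4+2] of the 2-silyloxydiene C10=C1(OSi)–C2=C3 with C5=C4), first C5–C10, then the ring-closing C3–C4 bond.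
3. Enabling feature: C4 of ring A carries two CH2OH groups, so it is a reduced malonate carbon; as C(CO2Me)2 it makes C5=C4 an acceptor for C10 and then the donor that attacks C3. The six atoms of ring A (C1, C2, C3, C4, C5, C10) therefore map onto diene plus dienophile, and the second new bond (C5–C10) closes ring B at the methyl-bearing quaternary carbon.
4. 24 ⇐ methyl ketone 15 (Mannich base, Knoevenagel) ⇐ ester 12 ⇐ Ireland–Claisen rearrangement of ester 7; C8 and C9 come by chirality transfer from the single carbinol stereocentre of 4 (CBS reduction of enone 3, made by cross-metathesis of 1 and 2), and C5 and C10 are relayed from C9 in the key step.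
5. Ring order: B and A together (step 12), butenolide last (steps 20 and 21).

Key step: step 12

Remark: C1–C20 in the text are the labdane positions of the target (C10 = methyl-bearing ring-fusion carbon, C4 = carbon with two CH2OH, C17 = CH2OH on C8, C11/C12 = side-chain CH2 groups, C13–C16 = butenolide).
Remark: compounds 13–24 are carried as epimer mixtures at C10 (13 and 14 also at C1); this has no consequence because C10 becomes sp2 in 25.

**Route**

Step 1
Reactants: 1 4-(benzyloxy)but-1-ene; 2 3-methylbut-3-en-2-one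
Product: 3 (3E)-6-(benzyloxy)-3-methylhex-3-en-2-one
Conditions: Hoveyda–Grubbs II (5 mol %), 2 (4 equiv), CH2Cl2, 40 °C
Reagents that add atoms: none
Why: Olefin cross-metathesis of a terminal alkene with a 1,1-disubstituted enone should give the E-trisubstituted enone under thermodynamic control, the excess of 2 suppressing homodimerization of 1.

Step 2
Reactants: 3 (3E)-6-(benzyloxy)-3-methylhex-3-en-2-one
Product: 4 (2R,3E)-6-(benzyloxy)-3-methylhex-3-en-2-ol
Conditions: (S)-Me-CBS (10 mol %), BH3·SMe2, THF, −20 °C; MeOH quench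
Reagents that add atoms: none
Why: Corey–Bakshi–Shibata reduction with the α-methylalkenyl group as the large substituent should give the (R)-carbinol, the only stereocentre set by catalysis in the route.

Step 3
Reactants: 5 methyl 5,5-dimethoxypentanoate
Product: 6 5,5-dimethoxypentanoic acid
Conditions: LiOH, THF/H2O, rt; then 1 M HCl to pH 4, 0 °C
Reagents that add atoms: lithium hydroxide [Li+].[OH-]
Why: Saponification leaves the base-stable dimethyl acetal untouched, and acidification only to pH 4 in the cold avoids acetal hydrolysis.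

Step 4
Reactants: 4 (2R,3E)-6-(benzyloxy)-3-methylhex-3-en-2-ol; 6 5,5-dimethoxypentanoic acid
Product: 7 (2R,3E)-6-(benzyloxy)-3-methylhex-3-en-2-yl 5,5-dimethoxypentanoate
Conditions: DCC, DMAP (cat.), CH2Cl2, 0 °C → rt
Reagents that add atoms: none
Why: Steglich esterification acylates the secondary allylic alcohol under neutral conditions with retention at the carbinol carbon.

Step 5
Reactants: 7 (2R,3E)-6-(benzyloxy)-3-methylhex-3-en-2-yl 5,5-dimethoxypentanoate
Product: 12 methyl (2S,3R,4E)-3-[2-(benzyloxy)ethyl]-2-(3,3-dimethoxypropyl)-4-methylhex-4-enoate, via lithium enolate 8 (not isolated), via silyl ketene acetal 9 (not isolated), via trimethylsilyl ester 10 (not isolated), via carboxylic acid 11 (not isolated)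
Conditions: LDA, THF, −78 °C; TMSCl/Et3N, −78 °C → rt, then 50 °C; MeOH; TMSCHN2, 0 °C
Reagents that add atoms: (trimethylsilyl)diazomethane C[Si](C)(C)C=[N+]=[N-]
Why: Ireland–Claisen rearrangement: LDA in THF gives the E(O)-enolate, and the chair transition state with the carbinol methyl equatorial transfers the C–O stereocentre to C8 and C9 (anti) while forming the E-trisubstituted alkene; methanolysis and TMSCHN2 then give the methyl ester without an acidic work-up.

Step 6
Reactants: 12 methyl (2S,3R,4E)-3-[2-(benzyloxy)ethyl]-2-(3,3-dimethoxypropyl)-4-methylhex-4-enoate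
Product: 14 methyl (2S,3S)-3-[2-(benzyloxy)ethyl]-2-(3,3-dimethoxypropyl)-5-hydroxy-4-methylhexanoate (C4/C5 epimer mixture), via alkylborane 13 (not isolated)
Conditions: BH3·SMe2 (1.2 equiv), THF, 0 °C → rt; then aq. NaOAc, 30% H2O2, 0 °C → rt
Reagents that add atoms: hydrogen peroxide OO
Why: Hydroboration–oxidation places boron, and then oxygen, on the less substituted alkene carbon (C1); the two new stereocentres are uncontrolled and are erased in steps 7 and 12.

Step 7
Reactants: 14 methyl (2S,3S)-3-[2-(benzyloxy)ethyl]-2-(3,3-dimethoxypropyl)-5-hydroxy-4-methylhexanoate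
Product: 15 methyl (2S,3S)-3-[2-(benzyloxy)ethyl]-2-(3,3-dimethoxypropyl)-4-methyl-5-oxohexanoate (C4 epimer mixture)
Conditions: Dess–Martin periodinane, NaHCO3, CH2Cl2, 0 °C → rt
Reagents that add atoms: none
Why: Dess–Martin oxidation converts the secondary alcohol into the methyl ketone under buffered conditions that keep the acetal and leave C8 and C9 untouched.

Step 8
Reactants: 15 methyl (2S,3S)-3-[2-(benzyloxy)ethyl]-2-(3,3-dimethoxypropyl)-4-methyl-5-oxohexanoate; 16 N,N-dimethylmethaniminium iodide (Eschenmoser's salt)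
Product: 19 methyl (2S,3S)-3-[2-(benzyloxy)ethyl]-2-(3,3-dimethoxypropyl)-7-(dimethylamino)-4-methyl-5-oxoheptanoate (C4 epimer mixture), via lithium enolate 17 (not isolated), via trimethylsilyl enol ether 18 (not isolated)
Conditions: LDA, TMSCl (internal quench), THF, −78 °C; then 16, CH2Cl2, rt; aq. NaHCO3
Reagents that add atoms: none
Why: Kinetic deprotonation occurs at the methyl group and the silyl enol ether undergoes a Mannich reaction with the iminium salt; immediate silyl trapping prevents Claisen-type attack of the enolate on the δ-ester.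

Step 9
Reactants: 19 methyl (2S,3S)-3-[2-(benzyloxy)ethyl]-2-(3,3-dimethoxypropyl)-7-(dimethylamino)-4-methyl-5-oxoheptanoate
Product: 20 methyl (2S,3S)-3-[2-(benzyloxy)ethyl]-7-(dimethylamino)-4-methyl-5-oxo-2-(3-oxopropyl)heptanoate (C4 epimer mixture)
Conditions: 1 M HCl, THF, 0 °C → rt; then NaHCO3; used at once
Reagents that add atoms: water O
Why: Acid hydrolysis of the dimethyl acetal liberates the aldehyde while the amine is held as its ammonium salt.

Step 10
Reactants: 20 methyl (2S,3S)-3-[2-(benzyloxy)ethyl]-7-(dimethylamino)-4-methyl-5-oxo-2-(3-oxopropyl)heptanoate; 21 dimethyl malonate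
Product: 22 trimethyl (5S,6S)-6-[2-(benzyloxy)ethyl]-10-(dimethylamino)-7-methyl-8-oxodec-1-ene-1,1,5-tricarboxylate (C7 epimer mixture)
Conditions: TiCl4, pyridine, THF, 0 °C → rt
Reagents that add atoms: none
Why: TiCl4/pyridine-mediated Knoevenagel condensation joins malonate to the aldehyde much faster than to the hindered ketone and avoids enamine pathways.

Step 11
Reactants: 22 trimethyl (5S,6S)-6-[2-(benzyloxy)ethyl]-10-(dimethylamino)-7-methyl-8-oxodec-1-ene-1,1,5-tricarboxylate
Product: 24 trimethyl (5S,6S)-6-[2-(benzyloxy)ethyl]-7-methyl-8-oxodeca-1,9-diene-1,1,5-tricarboxylate (C7 epimer mixture), via methiodide 23 (not isolated)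
Conditions: MeI, MeCN, rt; evaporate; then CH2Cl2, sat. aq. NaHCO3, 0 °C → rt; used at once
Reagents that add atoms: none
Why: Exhaustive methylation and Hofmann-type (E1cB) elimination of the Mannich base is the classical mild release of a vinyl ketone, and the alkylidene malonate is inert to MeI and bicarbonate.

Step 12
Reactants: 24 trimethyl (5S,6S)-6-[2-(benzyloxy)ethyl]-7-methyl-8-oxodeca-1,9-diene-1,1,5-tricarboxylate
Product: 27 trimethyl (4aS,5R,6S,8aS)-5-[2-(benzyloxy)ethyl]-4a-methyl-4-oxodecahydronaphthalene-1,1,6-tricarboxylate, via silyloxydiene 25 (not isolated), via silyl enol ether 26 (not isolated)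
Conditions: TBSOTf, i-Pr2NEt, CH2Cl2 (0.01 M), −78 °C → rt; then 1 M HCl, THF, 0 °C → rt
Reagents that add atoms: none
Why: Soft enolization of the α′-methine C10–H gives the cross-conjugated 2-silyloxydiene 25, whose nucleophilic terminus C10 adds to C5 of the silyl-triflate-activated alkylidene malonate (Mukaiyama–Michael addition), after which the malonate silyl ketene acetal at C4 adds to the vinyl ketone β-carbon C3; this silyl triflate/amine-mediated intramolecular double Michael addition is equivalent to an intramolecular Diels–Alder reaction of an in situ 2-silyloxydiene, which is the closest known reaction type. Ring B closes 6-exo-trig at the malonate acceptor through a chair, and ring A closes 6-endo-trig at the enone by the C3–C4 bond (or both bonds form in one fused-mode [4+2] when the diene is s-cis). At C10, A(1,3) strain between the C1 substituent cis to C9 (OTBS or vinyl, for either geometry of 25) and the C9 substituents holds C9–H in the diene plane, so C5, tethered through C8, bonds to the face that puts the methyl group axial on ring B and anti to C9–H, with the C9 side chain equatorial. At C5, the bulky malonate carbon stays equatorial in the same chair, which places C5–H anti to the C10 methyl (trans ring fusion), while C8 and C9 are carried from 24 with both substituents equatorial. The step needs trans fusion and 1,2-induction from C9, and the temporary C1 oxygen secures both, because it makes C10 the nucleophilic diene terminus (polarity-matched with C5) and acts as the steric directing group that excludes the cis-fused transition state. The C10 epimers of 24 converge because C10 is sp2 in 25.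

Step 13
Reactants: 27 trimethyl (4aS,5R,6S,8aS)-5-[2-(benzyloxy)ethyl]-4a-methyl-4-oxodecahydronaphthalene-1,1,6-tricarboxylate
Product: 29 trimethyl (4aS,5R,6S,8aS)-5-[2-(benzyloxy)ethyl]-4a-methyl-4-{[(trifluoromethyl)sulfonyl]oxy}-1,2,4a,5,6,7,8,8a-octahydronaphthalene-1,1,6-tricarboxylate, via potassium enolate 28 (not isolated)
Conditions: KHMDS, THF, −78 °C; PhNTf2, −78 → 0 °C
Reagents that add atoms: N-phenylbis(trifluoromethanesulfonimide) O=S(=O)(N(c1ccccc1)S(=O)(=O)C(F)(F)F)C(F)(F)F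
Why: Enol triflate formation is regiochemically unambiguous because the ketone can enolize only toward C2 (C10 is quaternary).

Step 14
Reactants: 29 trimethyl (4aS,5R,6S,8aS)-5-[2-(benzyloxy)ethyl]-4a-methyl-4-{[(trifluoromethyl)sulfonyl]oxy}-1,2,4a,5,6,7,8,8a-octahydronaphthalene-1,1,6-tricarboxylate
Product: 30 trimethyl (4aS,5R,6S,8aS)-5-[2-(benzyloxy)ethyl]-4a-methyl-1,2,4a,5,6,7,8,8a-octahydronaphthalene-1,1,6-tricarboxylate
Conditions: Pd(OAc)2 (5 mol %), PPh3 (10 mol %), HCO2H, n-Bu3N, DMF, 60 °C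
Reagents that add atoms: none
Why: Palladium-catalysed formate reduction of the enol triflate replaces OTf by H without touching the esters or the benzyl ether.

Step 15
Reactants: 30 trimethyl (4aS,5R,6S,8aS)-5-[2-(benzyloxy)ethyl]-4a-methyl-1,2,4a,5,6,7,8,8a-octahydronaphthalene-1,1,6-tricarboxylate
Product: 31 {(4aS,5R,6S,8aS)-5-[2-(benzyloxy)ethyl]-4a-methyl-1,2,4a,5,6,7,8,8a-octahydronaphthalene-1,1,6-triyl}trimethanol
Conditions: LiAlH4, THF, 0 °C → reflux; H2O, 15% NaOH, H2O work-up
Reagents that add atoms: none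
Why: Hydride reduction of the three methyl esters gives the three primary alcohols of the target in one operation; the ring alkene and the benzyl ether are inert.

Step 16
Reactants: 31 {(4aS,5R,6S,8aS)-5-[2-(benzyloxy)ethyl]-4a-methyl-1,2,4a,5,6,7,8,8a-octahydronaphthalene-1,1,6-triyl}trimethanol
Product: 32 tris(tert-butyldimethylsilyl) ether of 31
Conditions: TBSOTf, 2,6-lutidine, CH2Cl2, −78 → 0 °C
Reagents that add atoms: tert-butyldimethylsilyl triflate CC(C)(C)[Si](C)(C)OS(=O)(=O)C(F)(F)F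
Why: Silylation with the silyl triflate protects all three primary hydroxyls, including the two neopentylic ones on C4.

Step 17
Reactants: 32 tris(tert-butyldimethylsilyl) ether of 31
Product: 33 2-[(1R,2S,4aS,8aS)-2,5,5-tris({[tert-butyl(dimethyl)silyl]oxy}methyl)-8a-methyldecahydronaphthalen-1-yl]ethan-1-ol
Conditions: H2 (1 atm), 10% Pd/C, EtOAc, rt
Reagents that add atoms: none
Why: Catalytic hydrogenation saturates the cis-disubstituted ring alkene and hydrogenolyses the benzyl ether in the same operation; no stereocentre is formed and the silyl ethers are stable in EtOAc.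

Step 18
Reactants: 33 2-[(1R,2S,4aS,8aS)-2,5,5-tris({[tert-butyl(dimethyl)silyl]oxy}methyl)-8a-methyldecahydronaphthalen-1-yl]ethan-1-ol
Product: 34 {[(1R,2S,4aS,8aS)-1-(2-iodoethyl)-8a-methyldecahydronaphthalene-2,5,5-triyl]tris(methyleneoxy)}tris[tert-butyl(dimethyl)silane]
Conditions: I2, PPh3, imidazole, CH2Cl2, 0 °C → rt
Reagents that add atoms: iodine II
Why: Appel-type iodination converts the only free primary alcohol into the iodide, with imidazole buffering the silyl ethers.

Step 19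
Reactants: 35 3-bromooxolan-2-one (α-bromo-γ-butyrolactone); 36 benzenethiol
Product: 37 3-(phenylsulfanyl)oxolan-2-one
Conditions: Et3N, CH2Cl2, 0 °C → rt
Reagents that add atoms: none
Why: SN2 displacement of the activated α-bromide by thiolate gives the α-phenylthio lactone.

Step 20
Reactants: 37 3-(phenylsulfanyl)oxolan-2-one; 34 {[(1R,2S,4aS,8aS)-1-(2-iodoethyl)-8a-methyldecahydronaphthalene-2,5,5-triyl]tris(methyleneoxy)}tris[tert-butyl(dimethyl)silane]
Product: 39 3-{2-[(1R,2S,4aS,8aS)-2,5,5-tris({[tert-butyl(dimethyl)silyl]oxy}methyl)-8a-methyldecahydronaphthalen-1-yl]ethyl}-3-(phenylsulfanyl)oxolan-2-one (epimer mixture at the lactone α-carbon), via lithium enolate 38 (not isolated)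
Conditions: LiHMDS, THF/DMPU, −78 °C; then 34, −78 °C → rt
Reagents that add atoms: none
Why: Alkylation of the sulfur-stabilised lactone enolate with the unhindered primary iodide forms the C12–C13 bond; the new quaternary centre is destroyed in step 21.

Step 21
Reactants: 39 3-{2-[(1R,2S,4aS,8aS)-2,5,5-tris({[tert-butyl(dimethyl)silyl]oxy}methyl)-8a-methyldecahydronaphthalen-1-yl]ethyl}-3-(phenylsulfanyl)oxolan-2-one
Product: 41 3-{2-[(1R,2S,4aS,8aS)-2,5,5-tris({[tert-butyl(dimethyl)silyl]oxy}methyl)-8a-methyldecahydronaphthalen-1-yl]ethyl}furan-2(5H)-one, via sulfoxide 40 (not isolated)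
Conditions: mCPBA (1.0 equiv), CH2Cl2, −78 °C; NaHCO3 wash; then toluene, 110 °C
Reagents that add atoms: none
Why: Sulfide oxidation followed by thermal syn-elimination of the sulfoxide toward the ring CH2 is the established route to 3-alkylfuran-2(5H)-ones and should give the endocyclic butenolide.

Step 22
Reactants: 41 3-{2-[(1R,2S,4aS,8aS)-2,5,5-tris({[tert-butyl(dimethyl)silyl]oxy}methyl)-8a-methyldecahydronaphthalen-1-yl]ethyl}furan-2(5H)-one
Product: 42 3-{2-[(1R,2S,4aS,8aS)-2,5,5-tris(hydroxymethyl)-8a-methyldecahydronaphthalen-1-yl]ethyl}furan-2(5H)-one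
Conditions: HF·pyridine, THF, 0 °C → rt
Reagents that add atoms: none
Why: Fluoride-mediated desilylation under mildly acidic conditions removes the three silyl ethers and leaves the base-sensitive butenolide intact.

**Compound list**

1 | 4-(benzyloxy)but-1-ene | C=CCCOCc1ccccc1 | starting material
2 | 3-methylbut-3-en-2-one | CC(=O)C(C)=C | starting material
3 | (3E)-6-(benzyloxy)-3-methylhex-3-en-2-one | CC(=O)/C(C)=C/CCOCc1ccccc1 | intermediate
4 | (2R,3E)-6-(benzyloxy)-3-methylhex-3-en-2-ol | C[C@@H](O)/C(C)=C/CCOCc1ccccc1 | intermediate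
5 | methyl 5,5-dimethoxypentanoate | COC(=O)CCCC(OC)OC | starting material
6 | 5,5-dimethoxypentanoic acid | OC(=O)CCCC(OC)OC | intermediate
7 | (2R,3E)-6-(benzyloxy)-3-methylhex-3-en-2-yl 5,5-dimethoxypentanoate | COC(OC)CCCC(=O)O[C@H](C)/C(C)=C/CCOCc1ccccc1 | intermediate
8 | lithium E(O)-enolate of 7 (OLi trans to the chain) | [Li]O/C(O[C@H](C)/C(C)=C/CCOCc1ccccc1)=C/CCC(OC)OC | intermediate
9 | (E)-trimethylsilyl ketene acetal of 7 (OSiMe3 trans to the chain) | C[Si](C)(C)O/C(O[C@H](C)/C(C)=C/CCOCc1ccccc1)=C/CCC(OC)OC | intermediate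
10 | trimethylsilyl (2S,3R,4E)-3-[2-(benzyloxy)ethyl]-2-(3,3-dimethoxypropyl)-4-methylhex-4-enoate | C[Si](C)(C)OC(=O)[C@@H](CCC(OC)OC)[C@H](/C(C)=C/C)CCOCc1ccccc1 | intermediate
11 | (2S,3R,4E)-3-[2-(benzyloxy)ethyl]-2-(3,3-dimethoxypropyl)-4-methylhex-4-enoic acid | OC(=O)[C@@H](CCC(OC)OC)[C@H](/C(C)=C/C)CCOCc1ccccc1 | intermediate
12 | methyl (2S,3R,4E)-3-[2-(benzyloxy)ethyl]-2-(3,3-dimethoxypropyl)-4-methylhex-4-enoate | COC(=O)[C@@H](CCC(OC)OC)[C@H](/C(C)=C/C)CCOCc1ccccc1 | intermediate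
13 | alkylborane from 12 (BH2 on C5 of the hexanoate chain, drawn as the monoalkylborane; C4/C5 epimers) | COC(=O)[C@@H](CCC(OC)OC)[C@H](C(C)C(C)B)CCOCc1ccccc1 | intermediate
14 | methyl (2S,3S)-3-[2-(benzyloxy)ethyl]-2-(3,3-dimethoxypropyl)-5-hydroxy-4-methylhexanoate (C4/C5 epimer mixture) | COC(=O)[C@@H](CCC(OC)OC)[C@H](C(C)C(C)O)CCOCc1ccccc1 | intermediate
15 | methyl (2S,3S)-3-[2-(benzyloxy)ethyl]-2-(3,3-dimethoxypropyl)-4-methyl-5-oxohexanoate (C4 epimer mixture) | COC(=O)[C@@H](CCC(OC)OC)[C@H](C(C)C(C)=O)CCOCc1ccccc1 | intermediate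
16 | N,N-dimethylmethaniminium iodide (Eschenmoser's salt) | C=[N+](C)C.[I-] | starting material
17 | lithium enolate of 15 (terminal, kinetic) | COC(=O)[C@@H](CCC(OC)OC)[C@H](C(C)C(=C)O[Li])CCOCc1ccccc1 | intermediate
18 | trimethylsilyl enol ether of 15 (terminal) | COC(=O)[C@@H](CCC(OC)OC)[C@H](C(C)C(=C)O[Si](C)(C)C)CCOCc1ccccc1 | intermediate
19 | methyl (2S,3S)-3-[2-(benzyloxy)ethyl]-2-(3,3-dimethoxypropyl)-7-(dimethylamino)-4-methyl-5-oxoheptanoate (C4 epimer mixture) | COC(=O)[C@@H](CCC(OC)OC)[C@H](C(C)C(=O)CCN(C)C)CCOCc1ccccc1 | intermediate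
20 | methyl (2S,3S)-3-[2-(benzyloxy)ethyl]-7-(dimethylamino)-4-methyl-5-oxo-2-(3-oxopropyl)heptanoate (C4 epimer mixture) | COC(=O)[C@@H](CCC=O)[C@H](C(C)C(=O)CCN(C)C)CCOCc1ccccc1 | intermediate
21 | dimethyl malonate | COC(=O)CC(=O)OC | starting material
22 | trimethyl (5S,6S)-6-[2-(benzyloxy)ethyl]-10-(dimethylamino)-7-methyl-8-oxodec-1-ene-1,1,5-tricarboxylate (C7 epimer mixture) | COC(=O)[C@@H](CCC=C(C(=O)OC)C(=O)OC)[C@H](C(C)C(=O)CCN(C)C)CCOCc1ccccc1 | intermediate
23 | methiodide (trimethylammonium iodide) of 22 | COC(=O)[C@@H](CCC=C(C(=O)OC)C(=O)OC)[C@H](C(C)C(=O)CC[N+](C)(C)C)CCOCc1ccccc1.[I-] | intermediate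
24 | trimethyl (5S,6S)-6-[2-(benzyloxy)ethyl]-7-methyl-8-oxodeca-1,9-diene-1,1,5-tricarboxylate (C7 epimer mixture) | COC(=O)[C@@H](CCC=C(C(=O)OC)C(=O)OC)[C@H](C(C)C(=O)C=C)CCOCc1ccccc1 | intermediate
25 | trimethyl (5S,6R)-6-[2-(benzyloxy)ethyl]-8-[(tert-butyldimethylsilyl)oxy]-7-methyldeca-1,7,9-triene-1,1,5-tricarboxylate (2-silyloxydiene, E/Z mixture at C7=C8) | COC(=O)[C@@H](CCC=C(C(=O)OC)C(=O)OC)[C@H](C(C)=C(O[Si](C)(C)C(C)(C)C)C=C)CCOCc1ccccc1 | intermediate
26 | trimethyl (4aS,5R,6S,8aS)-5-[2-(benzyloxy)ethyl]-4-[(tert-butyldimethylsilyl)oxy]-4a-methyl-1,2,4a,5,6,7,8,8a-octahydronaphthalene-1,1,6-tricarboxylate | C[C@@]12C(O[Si](C)(C)C(C)(C)C)=CCC(C(=O)OC)(C(=O)OC)[C@H]1CC[C@H](C(=O)OC)[C@H]2CCOCc1ccccc1 | intermediate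
27 | trimethyl (4aS,5R,6S,8aS)-5-[2-(benzyloxy)ethyl]-4a-methyl-4-oxodecahydronaphthalene-1,1,6-tricarboxylate (trans-fused) | C[C@@]12C(=O)CCC(C(=O)OC)(C(=O)OC)[C@H]1CC[C@H](C(=O)OC)[C@H]2CCOCc1ccccc1 | intermediate
28 | potassium enolate of 27 (C1–C2 enolate) | C[C@@]12C(O[K])=CCC(C(=O)OC)(C(=O)OC)[C@H]1CC[C@H](C(=O)OC)[C@H]2CCOCc1ccccc1 | intermediate
29 | trimethyl (4aS,5R,6S,8aS)-5-[2-(benzyloxy)ethyl]-4a-methyl-4-{[(trifluoromethyl)sulfonyl]oxy}-1,2,4a,5,6,7,8,8a-octahydronaphthalene-1,1,6-tricarboxylate | C[C@@]12C(OS(=O)(=O)C(F)(F)F)=CCC(C(=O)OC)(C(=O)OC)[C@H]1CC[C@H](C(=O)OC)[C@H]2CCOCc1ccccc1 | intermediate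
30 | trimethyl (4aS,5R,6S,8aS)-5-[2-(benzyloxy)ethyl]-4a-methyl-1,2,4a,5,6,7,8,8a-octahydronaphthalene-1,1,6-tricarboxylate | C[C@@]12C=CCC(C(=O)OC)(C(=O)OC)[C@H]1CC[C@H](C(=O)OC)[C@H]2CCOCc1ccccc1 | intermediate
31 | {(4aS,5R,6S,8aS)-5-[2-(benzyloxy)ethyl]-4a-methyl-1,2,4a,5,6,7,8,8a-octahydronaphthalene-1,1,6-triyl}trimethanol | C[C@@]12C=CCC(CO)(CO)[C@H]1CC[C@H](CO)[C@H]2CCOCc1ccccc1 | intermediate
32 | tris(tert-butyldimethylsilyl) ether of 31 | C[C@@]12C=CCC(CO[Si](C)(C)C(C)(C)C)(CO[Si](C)(C)C(C)(C)C)[C@H]1CC[C@H](CO[Si](C)(C)C(C)(C)C)[C@H]2CCOCc1ccccc1 | intermediate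
33 | 2-[(1R,2S,4aS,8aS)-2,5,5-tris({[tert-butyl(dimethyl)silyl]oxy}methyl)-8a-methyldecahydronaphthalen-1-yl]ethan-1-ol | C[C@@]12CCCC(CO[Si](C)(C)C(C)(C)C)(CO[Si](C)(C)C(C)(C)C)[C@H]1CC[C@H](CO[Si](C)(C)C(C)(C)C)[C@H]2CCO | intermediate
34 | {[(1R,2S,4aS,8aS)-1-(2-iodoethyl)-8a-methyldecahydronaphthalene-2,5,5-triyl]tris(methyleneoxy)}tris[tert-butyl(dimethyl)silane] | C[C@@]12CCCC(CO[Si](C)(C)C(C)(C)C)(CO[Si](C)(C)C(C)(C)C)[C@H]1CC[C@H](CO[Si](C)(C)C(C)(C)C)[C@H]2CCI | intermediate
35 | 3-bromooxolan-2-one (α-bromo-γ-butyrolactone) | O=C1OCCC1Br | starting material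
36 | benzenethiol | Sc1ccccc1 | starting material
37 | 3-(phenylsulfanyl)oxolan-2-one | O=C1OCCC1Sc1ccccc1 | intermediate
38 | lithium enolate of 37 | [Li]OC1=C(Sc2ccccc2)CCO1 | intermediate
39 | 3-{2-[(1R,2S,4aS,8aS)-2,5,5-tris({[tert-butyl(dimethyl)silyl]oxy}methyl)-8a-methyldecahydronaphthalen-1-yl]ethyl}-3-(phenylsulfanyl)oxolan-2-one (epimers at the lactone α-carbon) | C[C@@]12CCCC(CO[Si](C)(C)C(C)(C)C)(CO[Si](C)(C)C(C)(C)C)[C@H]1CC[C@H](CO[Si](C)(C)C(C)(C)C)[C@H]2CCC1(Sc2ccccc2)CCOC1=O | intermediate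
40 | sulfoxide of 39 (3-(benzenesulfinyl) lactone) | C[C@@]12CCCC(CO[Si](C)(C)C(C)(C)C)(CO[Si](C)(C)C(C)(C)C)[C@H]1CC[C@H](CO[Si](C)(C)C(C)(C)C)[C@H]2CCC1(S(=O)c2ccccc2)CCOC1=O | intermediate
41 | 3-{2-[(1R,2S,4aS,8aS)-2,5,5-tris({[tert-butyl(dimethyl)silyl]oxy}methyl)-8a-methyldecahydronaphthalen-1-yl]ethyl}furan-2(5H)-one | C[C@@]12CCCC(CO[Si](C)(C)C(C)(C)C)(CO[Si](C)(C)C(C)(C)C)[C@H]1CC[C@H](CO[Si](C)(C)C(C)(C)C)[C@H]2CCC1=CCOC1=O | intermediate
42 | 3-{2-[(1R,2S,4aS,8aS)-2,5,5-tris(hydroxymethyl)-8a-methyldecahydronaphthalen-1-yl]ethyl}furan-2(5H)-one | C[C@@]12CCCC(CO)(CO)[C@H]1CC[C@H](CO)[C@H]2CCC1=CCOC1=O | target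

**Summary and risks**

Total step count: 22 (steps 3 and 19 are side-branch preparations). Longest linear sequence: 20 steps (1, 2, 4–18, 20–22).

Steps most likely to fail:

1. Step 12 (key step). The vinyl ketone may be consumed by intermolecular conjugate addition or oligomerization before the hindered C10–H is enolized, or the cascade may stop after the first ring closure. Fallback (stepwise annulation; sets out from 15, comes back at 27): acetal hydrolysis of 15 (1 M HCl, THF) should give the keto aldehyde methyl (2S,3S)-3-[2-(benzyloxy)ethyl]-4-methyl-5-oxo-2-(3-oxopropyl)hexanoate F1. TiCl4/pyridine Knoevenagel condensation with 21 should give the methyl ketone trimethyl (5S,6S)-6-[2-(benzyloxy)ethyl]-7-methyl-8-oxonon-1-ene-1,1,5-tricarboxylate F2. TBSOTf/Et3N then converts the ketone into its more substituted silyl enol ether, which closes ring B alone by intramolecular Mukaiyama–Michael addition under the same chair and A(1,3) control, giving dimethyl 2-[(1R,2S,3R,4S)-2-acetyl-3-[2-(benzyloxy)ethyl]-4-(methoxycarbonyl)-2-methylcyclohexyl]propanedioate F3. Double deprotonation (LDA, 2.2 equiv; malonate first, then the methyl ketone) and reaction of the ketone enolate with 16 should give the Mannich base dimethyl 2-[(1R,2S,3R,4S)-3-[2-(benzyloxy)ethyl]-2-[3-(dimethylamino)propanoyl]-4-(methoxycarbonyl)-2-methylcyclohexyl]propanedioate F4. MeI and then DBU release the vinyl ketone next to the malonate, which closes ring A by 6-endo Michael addition (C3–C4) to give 27.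

2. Step 10. Enolization of the 1,7-keto aldehyde (intramolecular aldol) and premature β-elimination of dimethylamine may compete with the condensation. Fallback (ketone masked at the alcohol oxidation level; sets out from 19, comes back at 22): NaBH4 reduction of 19 should give the amino alcohol methyl (2S,3S)-3-[2-(benzyloxy)ethyl]-2-(3,3-dimethoxypropyl)-7-(dimethylamino)-5-hydroxy-4-methylheptanoate F5. Acetal hydrolysis (1 M HCl, THF) gives the hydroxy aldehyde methyl (2S,3S)-3-[2-(benzyloxy)ethyl]-7-(dimethylamino)-5-hydroxy-4-methyl-2-(3-oxopropyl)heptanoate F6. Knoevenagel condensation with 21 gives trimethyl (5S,6S)-6-[2-(benzyloxy)ethyl]-10-(dimethylamino)-8-hydroxy-7-methyldec-1-ene-1,1,5-tricarboxylate F7, and Parikh–Doering oxidation of the secondary alcohol returns the ketone 22.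

3. Step 1. Homodimerization of 1 and slow turnover with the electron-poor 1,1-disubstituted partner may leave little cross product, or the E/Z ratio may erode. Fallback (carbonyl olefination; sets out from 1, comes back at 3): ozonolysis of 1 (O3, then PPh3) should give 3-(benzyloxy)propanal F8. Wittig reaction with ethyl 2-(triphenylphosphoranylidene)propanoate gives ethyl (2E)-5-(benzyloxy)-2-methylpent-2-enoate F9. MeNHOMe·HCl/i-PrMgCl converts the ester into the Weinreb amide (2E)-5-(benzyloxy)-N-methoxy-N,2-dimethylpent-2-enamide F10, and MeMgBr gives 3.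

Further compounds
F1 | step 12 | methyl (2S,3S)-3-[2-(benzyloxy)ethyl]-4-methyl-5-oxo-2-(3-oxopropyl)hexanoate | COC(=O)[C@@H](CCC=O)[C@H](C(C)C(C)=O)CCOCc1ccccc1
F2 | step 12 | trimethyl (5S,6S)-6-[2-(benzyloxy)ethyl]-7-methyl-8-oxonon-1-ene-1,1,5-tricarboxylate | COC(=O)[C@@H](CCC=C(C(=O)OC)C(=O)OC)[C@H](C(C)C(C)=O)CCOCc1ccccc1
F3 | step 12 | dimethyl 2-[(1R,2S,3R,4S)-2-acetyl-3-[2-(benzyloxy)ethyl]-4-(methoxycarbonyl)-2-methylcyclohexyl]propanedioate | C[C@@]1(C(C)=O)[C@@H](C(C(=O)OC)C(=O)OC)CC[C@H](C(=O)OC)[C@H]1CCOCc1ccccc1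
F4 | step 12 | dimethyl 2-[(1R,2S,3R,4S)-3-[2-(benzyloxy)ethyl]-2-[3-(dimethylamino)propanoyl]-4-(methoxycarbonyl)-2-methylcyclohexyl]propanedioate | C[C@@]1(C(=O)CCN(C)C)[C@@H](C(C(=O)OC)C(=O)OC)CC[C@H](C(=O)OC)[C@H]1CCOCc1ccccc1
F5 | step 10 | methyl (2S,3S)-3-[2-(benzyloxy)ethyl]-2-(3,3-dimethoxypropyl)-7-(dimethylamino)-5-hydroxy-4-methylheptanoate | COC(=O)[C@@H](CCC(OC)OC)[C@H](C(C)C(O)CCN(C)C)CCOCc1ccccc1
F6 | step 10 | methyl (2S,3S)-3-[2-(benzyloxy)ethyl]-7-(dimethylamino)-5-hydroxy-4-methyl-2-(3-oxopropyl)heptanoate | COC(=O)[C@@H](CCC=O)[C@H](C(C)C(O)CCN(C)C)CCOCc1ccccc1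
F7 | step 10 | trimethyl (5S,6S)-6-[2-(benzyloxy)ethyl]-10-(dimethylamino)-8-hydroxy-7-methyldec-1-ene-1,1,5-tricarboxylate | COC(=O)[C@@H](CCC=C(C(=O)OC)C(=O)OC)[C@H](C(C)C(O)CCN(C)C)CCOCc1ccccc1
F8 | step 1 | 3-(benzyloxy)propanal | O=CCCOCc1ccccc1
F9 | step 1 | ethyl (2E)-5-(benzyloxy)-2-methylpent-2-enoate | CCOC(=O)/C(C)=C/CCOCc1ccccc1
F10 | step 1 | (2E)-5-(benzyloxy)-N-methoxy-N,2-dimethylpent-2-enamide | CON(C)C(=O)/C(C)=C/CCOCc1ccccc1
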